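**Retrosynthetic overview**
1. Notation: upper flavan = rings A (benzo), C (pyran), B (2-aryl); lower epiafzelechin unit = rings D, F, E, its atoms marked L (C8L); ArL = (2R,3R)-3,5,7-tris(benzyloxy)-2-[4-(benzyloxy)phenyl]chroman-8-yl.
2. After global debenzylation, ring C is opened at O1–C8a to the seco triarylpropanol 15, whose ring A is a plain 4-hydroxyphenyl group with C8a still C–H.
3. Enabling feature: in ring A the C7 hydroxyl is para to C4a and C8a is ortho to C4a, so oxygenation at C4a gives a p-quinol whose enone β-carbon is C8a, six atoms from the C2 hydroxyl; after O1–C8a closure the C4a hydroxyl leaves as water and ring A re-aromatises (C5 and C8a give the same chroman).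
4. 15 comes from C2–OH by CBS reduction, C4–C4a by rhodium-catalysed asymmetric 1,4-addition of (4-hydroxyphenyl)boronic acid, C3–C4 by Claisen–Schmidt condensation, and C4–C8L by formylation of 8-bromo-tetra-O-benzyl-epiafzelechin.
5. Ring order: rings D, E, F arrive with (−)-epiafzelechin; ring C is the only ring formed, in the penultimate step.

Key step: step 8

Assumption: (−)-epiafzelechin (1) is taken as a purchasable natural product whose C2L/C3L stereocentres are carried through untouched.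

Step 1
Reactants: 1 (−)-epiafzelechin; 2 benzyl bromide
Product: 3 (2R,3R)-5,7-bis(benzyloxy)-2-[4-(benzyloxy)phenyl]chroman-3-ol
Conditions: BnBr (3.3 equiv), K2CO3, DMF, 0 °C → rt
Reagents that add atoms: benzyl bromide (2), BrCc1ccccc1
Why: Williamson ether synthesis in which K2CO3 ionises only the three phenols, so the secondary C3L hydroxyl stays free and no stereocentre is touched.

Step 2
Reactants: 3 tri-O-benzyl-epiafzelechin; 2 benzyl bromide
Product: 4 (2R,3R)-3,5,7-tris(benzyloxy)-2-[4-(benzyloxy)phenyl]chromane (ArL–H)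
Conditions: NaH, BnBr, DMF, 0 °C → rt
Reagents that add atoms: benzyl bromide (2), BrCc1ccccc1
Why: Williamson etherification of the sodium alkoxide of the C3L alcohol; with all phenols capped there is no ring-opening pathway that could epimerise C2L.

Step 3
Reactants: 4 ArL–H; 5 N-bromosuccinimide
Product: 6 (2R,3R)-3,5,7-tris(benzyloxy)-2-[4-(benzyloxy)phenyl]-8-bromochromane (ArL–Br)
Conditions: NBS, CH2Cl2, −78 °C → 0 °C
Reagents that add atoms: N-bromosuccinimide (5), O=C1CCC(=O)N1Br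
Why: Electrophilic aromatic bromination of the phloroglucinol-type ring D, which in 5,7-di-O-benzyl flavan-3-ols takes NBS at C8L in preference to C6L and so fixes the later linkage site.

Step 4
Reactants: 6 ArL–Br; 7 N,N-dimethylformamide
Product: 9 (2R,3R)-3,5,7-tris(benzyloxy)-2-[4-(benzyloxy)phenyl]chromane-8-carbaldehyde (ArL–CHO), via aryllithium 8 (not isolated)
Conditions: n-BuLi, THF, −78 °C; DMF, −78 °C → 0 °C; H2O
Reagents that add atoms: N,N-dimethylformamide (7), CN(C)C=O
Why: Bromine–lithium exchange followed by Bouveault formylation, the aryllithium being held between two alkoxy groups and formylated only at the former C–Br carbon.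

Step 5
Reactants: 9 ArL–CHO; 10 1-[4-(benzyloxy)phenyl]ethan-1-one
Product: 12 (E)-1-[4-(benzyloxy)phenyl]-3-ArL-prop-2-en-1-one, via aldol adduct 11 (not isolated)
Conditions: KOH, EtOH/THF, rt → 40 °C
Reagents that add atoms: 1-[4-(benzyloxy)phenyl]ethan-1-one (10), CC(=O)c1ccc(OCc2ccccc2)cc1
Why: Claisen–Schmidt aldol condensation in which E1cB dehydration of the aldol gives the conjugated (E)-enone as the thermodynamic alkene.

Step 6
Reactants: 12 (E)-enone; 13 (4-hydroxyphenyl)boronic acid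
Product: 14 (3S)-1-[4-(benzyloxy)phenyl]-3-(4-hydroxyphenyl)-3-ArL-propan-1-one
Conditions: [Rh(OH)((R)-BINAP)]2 (3 mol %), 13 (4 equiv), dioxane/H2O (10:1), 50 °C
Reagents that add atoms: (4-hydroxyphenyl)boronic acid (13), OB(O)c1ccc(O)cc1
Why: Hayashi–Miyaura asymmetric 1,4-addition (aryl transfer from boron to monovalent rhodium, enone insertion, hydrolysis of the rhodium enolate) in which the BINAP ligand sets the new C4 centre under catalyst control; the (R)-ligand is the enantiomer that the facial model for (E)-enones assigns to the 3S ketone, and (S)-BINAP would be used if the first run shows the opposite sense.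

Step 7
Reactants: 14 (3S)-ketone
Product: 15 (1S,3S)-1-[4-(benzyloxy)phenyl]-3-(4-hydroxyphenyl)-3-ArL-propan-1-ol
Conditions: (R)-2-methyl-CBS-oxazaborolidine, BH3·THF (excess), THF, −20 °C; MeOH, then aqueous work-up
Reagents that add atoms: none
Why: Corey–Bakshi–Shibata reduction in which the (R)-oxazaborolidine treats the aryl group as the large substituent and delivers hydride to give the (S)-carbinol (future C2) under reagent control, the free phenol only consuming extra borane.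

Step 8
Reactants: 15 (1S,3S)-seco alcohol
Product: 19 (2S,4S)-2-[4-(benzyloxy)phenyl]-4-ArL-chroman-7-ol, via peroxyquinol 16 (not isolated), via p-quinol 17 (not isolated), via hydroxy-enone 18 (not isolated)
Conditions: Oxone (2KHSO5·KHSO4·K2SO4), NaHCO3, MeCN/H2O, rt; phase cut into CH2Cl2, PPh3, 0 °C; DBU (0.1 equiv), rt; TsOH·H2O (0.5 equiv), rt (one pot, no isolation)
Reagents that add atoms: none
Why: Singlet oxygen generated from Oxone/NaHCO3 attacks the phenol of ring A at C4a, PPh3 reduces the peroxide to p-quinol 17, the C2 hydroxyl then adds in a DBU-catalysed oxa-Michael reaction to the dienone β-carbon C8a to form O1–C8a, and TsOH dehydrates the resulting arene hydrate (loss of the C4a hydroxyl and H8a) so that ring A re-aromatises with its original oxygen now at C7. The closest known reaction types are the Oxone-mediated conversion of p-(hydroxyalkyl)phenols into p-peroxyquinols and p-quinols with cyclisation to hydrobenzofuranones and hydrobenzopyranones, and the acid-promoted aromatisation of 4-hydroxycyclohexenones to phenols. Ring C closes in a 6-exo-trig mode. No new permanent stereocentre is made: C2 and C4 are retained because neither the C2–O bond nor C4–H is broken, and the transient C4a/C8a centres are erased on aromatisation. The step needs chemoselectivity for ring A and regioselectivity for C8a: only ring A carries a free phenol, singlet oxygen oxidises C4a without a phenoxonium cation (so the five-membered spiro-ether closure at C4a is not offered), and the two enone β-carbons C5 and C8a lead to the same chroman.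

Step 9
Reactants: 19 pentabenzyl flavan–flavanol
Product: 20 (2S,4S)-2-(4-hydroxyphenyl)-4-[(2R,3R)-3,5,7-trihydroxy-2-(4-hydroxyphenyl)chroman-8-yl]chroman-7-ol (target, 2,4-cis)
Conditions: H2 (1 atm), Pd(OH)2/C, THF/MeOH, rt
Reagents that add atoms: none
Why: Hydrogenolysis of the five benzyl ethers under mild conditions that leave the cyclic benzylic ether bonds O1–C2 and the diarylmethine C4 intact, as in the debenzylation of benzylated proanthocyanidins.

**Compound list**
1 | (−)-epiafzelechin, (2R,3R)-2-(4-hydroxyphenyl)chromane-3,5,7-triol | c1c(O)cc(O)c2c1O[C@H](c1ccc(O)cc1)[C@H](O)C2 | starting material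
2 | benzyl bromide | BrCc1ccccc1 | starting material
3 | (2R,3R)-5,7-bis(benzyloxy)-2-[4-(benzyloxy)phenyl]chroman-3-ol | c1c(OCc2ccccc2)cc(OCc2ccccc2)c2c1O[C@H](c1ccc(OCc3ccccc3)cc1)[C@H](O)C2 | intermediate
4 | (2R,3R)-3,5,7-tris(benzyloxy)-2-[4-(benzyloxy)phenyl]chromane (ArL–H) | c1c(OCc2ccccc2)cc(OCc2ccccc2)c2c1O[C@H](c1ccc(OCc3ccccc3)cc1)[C@H](OCc1ccccc1)C2 | intermediate
5 | N-bromosuccinimide | O=C1CCC(=O)N1Br | starting material
6 | (2R,3R)-3,5,7-tris(benzyloxy)-2-[4-(benzyloxy)phenyl]-8-bromochromane (ArL–Br) | Brc1c(OCc2ccccc2)cc(OCc2ccccc2)c2c1O[C@H](c1ccc(OCc3ccccc3)cc1)[C@H](OCc1ccccc1)C2 | intermediate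
7 | N,N-dimethylformamide | CN(C)C=O | starting material
8 | 8-lithio derivative ArL–Li | [Li]c1c(OCc2ccccc2)cc(OCc2ccccc2)c2c1O[C@H](c1ccc(OCc3ccccc3)cc1)[C@H](OCc1ccccc1)C2 | intermediate
9 | (2R,3R)-3,5,7-tris(benzyloxy)-2-[4-(benzyloxy)phenyl]chromane-8-carbaldehyde (ArL–CHO) | O=Cc1c(OCc2ccccc2)cc(OCc2ccccc2)c2c1O[C@H](c1ccc(OCc3ccccc3)cc1)[C@H](OCc1ccccc1)C2 | intermediate
10 | 1-[4-(benzyloxy)phenyl]ethan-1-one | CC(=O)c1ccc(OCc2ccccc2)cc1 | starting material
11 | aldol adduct, 1-[4-(benzyloxy)phenyl]-3-hydroxy-3-ArL-propan-1-one (both carbinol epimers) | O=C(CC(O)c1c(OCc2ccccc2)cc(OCc2ccccc2)c2c1O[C@H](c1ccc(OCc3ccccc3)cc1)[C@H](OCc1ccccc1)C2)c1ccc(OCc2ccccc2)cc1 | intermediate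
12 | (E)-1-[4-(benzyloxy)phenyl]-3-ArL-prop-2-en-1-one | O=C(/C=C/c1c(OCc2ccccc2)cc(OCc2ccccc2)c2c1O[C@H](c1ccc(OCc3ccccc3)cc1)[C@H](OCc1ccccc1)C2)c1ccc(OCc2ccccc2)cc1 | intermediate
13 | (4-hydroxyphenyl)boronic acid | OB(O)c1ccc(O)cc1 | starting material
14 | (3S)-1-[4-(benzyloxy)phenyl]-3-(4-hydroxyphenyl)-3-ArL-propan-1-one | O=C(C[C@@H](c1ccc(O)cc1)c1c(OCc2ccccc2)cc(OCc2ccccc2)c2c1O[C@H](c1ccc(OCc3ccccc3)cc1)[C@H](OCc1ccccc1)C2)c1ccc(OCc2ccccc2)cc1 | intermediate
15 | (1S,3S)-1-[4-(benzyloxy)phenyl]-3-(4-hydroxyphenyl)-3-ArL-propan-1-ol | O[C@@H](C[C@@H](c1ccc(O)cc1)c1c(OCc2ccccc2)cc(OCc2ccccc2)c2c1O[C@H](c1ccc(OCc3ccccc3)cc1)[C@H](OCc1ccccc1)C2)c1ccc(OCc2ccccc2)cc1 | intermediate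
16 | 4-hydroperoxy-4-[(1R,3S)-3-[4-(benzyloxy)phenyl]-3-hydroxy-1-ArL-propyl]cyclohexa-2,5-dien-1-one (side-chain geometry as in 15; the descriptor at the ArL-bearing carbon changes because C4a now carries oxygen) | O[C@@H](C[C@@H](C1(OO)C=CC(=O)C=C1)c1c(OCc2ccccc2)cc(OCc2ccccc2)c2c1O[C@H](c1ccc(OCc3ccccc3)cc1)[C@H](OCc1ccccc1)C2)c1ccc(OCc2ccccc2)cc1 | intermediate
17 | 4-hydroxy-4-[(1R,3S)-3-[4-(benzyloxy)phenyl]-3-hydroxy-1-ArL-propyl]cyclohexa-2,5-dien-1-one (p-quinol) | O[C@@H](C[C@@H](C1(O)C=CC(=O)C=C1)c1c(OCc2ccccc2)cc(OCc2ccccc2)c2c1O[C@H](c1ccc(OCc3ccccc3)cc1)[C@H](OCc1ccccc1)C2)c1ccc(OCc2ccccc2)cc1 | intermediate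
18 | (2S,4R)-2-[4-(benzyloxy)phenyl]-4a-hydroxy-4-ArL-2,3,4,4a,8,8a-hexahydro-7H-chromen-7-one (same geometry at C2/C4 as 19; C4a/C8a transient, not specified) | C(c1ccccc1)Oc1ccc(cc1)[C@@H]1C[C@H](c2c(OCc3ccccc3)cc(OCc3ccccc3)c3c2O[C@H](c2ccc(OCc4ccccc4)cc2)[C@H](OCc2ccccc2)C3)C2(O)C=CC(=O)CC2O1 | intermediate
19 | (2S,4S)-2-[4-(benzyloxy)phenyl]-4-ArL-chroman-7-ol | C(c1ccccc1)Oc1ccc(cc1)[C@@H]1C[C@H](c2c(OCc3ccccc3)cc(OCc3ccccc3)c3c2O[C@H](c2ccc(OCc4ccccc4)cc2)[C@H](OCc2ccccc2)C3)c2ccc(O)cc2O1 | intermediate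
20 | (2S,4S)-2-(4-hydroxyphenyl)-4-[(2R,3R)-3,5,7-trihydroxy-2-(4-hydroxyphenyl)chroman-8-yl]chroman-7-ol | Oc1ccc([C@@H]2C[C@H](c3c(O)cc(O)c4c3O[C@H](c3ccc(O)cc3)[C@H](O)C4)c3ccc(O)cc3O2)cc1 | target

**Step count and risks**
Total step count: 9. Longest linear sequence: 9 steps (1 → 20).

Three steps most likely to fail:

Step 8. Singlet oxygen or peroxymonosulfate may also oxygenate the electron-rich ring D. If acid is added before the oxa-Michael closure is complete, the open p-quinol can lose water towards a quinone methide and scramble C4. Prolonged acid could also open the benzylic O1–C2 bond and epimerise C2. Fallback (sets out from 12, returns at 20): the oxygen at C8a is displaced from a halide instead of being made by C–H oxidation. Rhodium-catalysed 1,4-addition of [4-(benzyloxy)-2-chlorophenyl]boronic acid to 12 under the step 6 conditions should give the chloro ketone F1. CBS reduction as in step 7 should give the chloro alcohol F2. Intramolecular Pd-catalysed C–O coupling (Buchwald etherification: Pd(OAc)2, 2-(di-tert-butylphosphino)-1,1'-binaphthyl, Cs2CO3, toluene, 80 °C) closes O1–C8a to the hexabenzyl flavan F3, and hydrogenolysis as in step 9 gives 20.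

Step 6. Aryl insertion at the hindered, electron-rich β-carbon may be slow, with protodeboronation of the boronic acid competing, and catalyst control may erode next to the bulky chiral fragment. Fallback (sets out from 6, returns at 14): the polarity at C4 is reversed. Aryllithium 8 (from 6 as in step 4) is added to 4-(tert-butyldimethylsilyloxy)benzaldehyde to give the diarylmethanol F4 (both carbinol epimers). Ketone 10 is converted with TMSOTf/Et3N into its trimethylsilyl enol ether F5. Bi(OTf)3-catalysed SN1 alkylation of F5 by the doubly stabilised benzhydryl cation from F4 gives the silyl-protected ketone F6 as both C3 epimers. TBAF frees the phenol; the two epimers, 14 and the (3R)-ketone F7, are diastereomers because ArL is enantiopure and are separated by chromatography.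

Step 7. Facial selectivity may be poor if the β,β-diarylethyl group competes with the aryl group as the large substituent, and the free phenol sequesters borane. Fallback (sets out from 14, returns at 15): NaBH4 (MeOH/THF, 0 °C) gives 15 together with its carbinol epimer, the (1R,3S)-alcohol F8. The diastereomers are separated by chromatography, and F8 is re-oxidised to 14 with MnO2 and recycled.

**Further compounds**
F1 | step 8 | 1-[4-(benzyloxy)phenyl]-3-[4-(benzyloxy)-2-chlorophenyl]-3-ArL-propan-1-one (same geometry at C3 as 14; CIP descriptor 3R because of chlorine) | O=C(C[C@@H](c1ccc(OCc2ccccc2)cc1Cl)c1c(OCc2ccccc2)cc(OCc2ccccc2)c2c1O[C@H](c1ccc(OCc3ccccc3)cc1)[C@H](OCc1ccccc1)C2)c1ccc(OCc2ccccc2)cc1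
F2 | step 8 | (1S)-1-[4-(benzyloxy)phenyl]-3-[4-(benzyloxy)-2-chlorophenyl]-3-ArL-propan-1-ol (C3 geometry as in 15) | O[C@@H](C[C@@H](c1ccc(OCc2ccccc2)cc1Cl)c1c(OCc2ccccc2)cc(OCc2ccccc2)c2c1O[C@H](c1ccc(OCc3ccccc3)cc1)[C@H](OCc1ccccc1)C2)c1ccc(OCc2ccccc2)cc1
F3 | step 8 | (2S,4S)-7-(benzyloxy)-2-[4-(benzyloxy)phenyl]-4-ArL-chromane | C(c1ccccc1)Oc1ccc(cc1)[C@@H]1C[C@H](c2c(OCc3ccccc3)cc(OCc3ccccc3)c3c2O[C@H](c2ccc(OCc4ccccc4)cc2)[C@H](OCc2ccccc2)C3)c2ccc(OCc3ccccc3)cc2O1
F4 | step 6 | [4-(tert-butyldimethylsilyloxy)phenyl](ArL)methanol (both carbinol epimers) | OC(c1ccc(O[Si](C)(C)C(C)(C)C)cc1)c1c(OCc2ccccc2)cc(OCc2ccccc2)c2c1O[C@H](c1ccc(OCc3ccccc3)cc1)[C@H](OCc1ccccc1)C2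
F5 | step 6 | 1-[4-(benzyloxy)phenyl]-1-(trimethylsilyloxy)ethene | C=C(O[Si](C)(C)C)c1ccc(OCc2ccccc2)cc1
F6 | step 6 | 1-[4-(benzyloxy)phenyl]-3-[4-(tert-butyldimethylsilyloxy)phenyl]-3-ArL-propan-1-one (both C3 epimers) | O=C(CC(c1ccc(O[Si](C)(C)C(C)(C)C)cc1)c1c(OCc2ccccc2)cc(OCc2ccccc2)c2c1O[C@H](c1ccc(OCc3ccccc3)cc1)[C@H](OCc1ccccc1)C2)c1ccc(OCc2ccccc2)cc1
F7 | step 6 | (3R)-1-[4-(benzyloxy)phenyl]-3-(4-hydroxyphenyl)-3-ArL-propan-1-one | O=C(C[C@H](c1ccc(O)cc1)c1c(OCc2ccccc2)cc(OCc2ccccc2)c2c1O[C@H](c1ccc(OCc3ccccc3)cc1)[C@H](OCc1ccccc1)C2)c1ccc(OCc2ccccc2)cc1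
F8 | step 7 | (1R,3S)-1-[4-(benzyloxy)phenyl]-3-(4-hydroxyphenyl)-3-ArL-propan-1-ol | O[C@H](C[C@@H](c1ccc(O)cc1)c1c(OCc2ccccc2)cc(OCc2ccccc2)c2c1O[C@H](c1ccc(OCc3ccccc3)cc1)[C@H](OCc1ccccc1)C2)c1ccc(OCc2ccccc2)cc1
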